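# Proposed synthesis of CNP0151194.1 via an acetaldehyde–diene cyclocondensation (L-fucal template)

## Structural features

The target is a six-carbon chain, C1' to C6', whose C1' carbinol carbon is bonded to C4 of a 2,4-disubstituted oxazole (ring A). C2 of ring A carries a methylene that ends at C5 of a second, otherwise unsubstituted oxazole (ring B). The chain holds four stereocentres: C1' (R) stands alone, separated by the C2' methylene from the contiguous triad C3' (S), C4' (S), C5' (S). Only O5' is acylated (hexadecanoate), while O1', O3' and O4' are free. In a Fischer projection O1', O3' and O4' lie on one side and O5' on the other, so C1'/C3' are 1,3-syn and C3'–C5' carry the L-lyxo pattern of 2-deoxy-L-fucose. Fragile points are the ester (cleavage or 1,2-migration to O4' under base), the heteroaryl carbinol at C1', the doubly activated methylene between the rings and the acidic C2–H of ring B; together they exclude strong bases and hard organometallics late in the route. The real difficulty is to build the oxygenated triad with one of three neighbouring secondary hydroxyls singled out for acylation, and to set the remote C1' centre independently. The key step exploits the fact that C1'–C5' and O5' fold into a 2,6-dideoxypyranose in which O4' and the C6' methyl are cis and O5' is the ring oxygen. A hetero-Diels–Alder reaction of acetaldehyde makes C4'–C5' and O5'–C1' with that cis relationship, and the ring then distinguishes O5' from O3'/O4' without any selective protection. The (1E,3Z) diene geometry, the (2S,3R) cis-pyranone and the (1'R,3'S,4'S,5'S) target were checked against each other and are mutually consistent.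

## Logic of the disconnections

**27 to 26.** The two C–O bonds of an isopropylidene ketal across O3'/O4' are added retrosynthetically. With these oxygens tied together, O5' and O1' are the only oxygens that ever need individual handling. The forward hydrolysis must not move the ester from O5' to O4', which calls for mild aqueous acid and no base.

**26 to 25.** The C1'–H bond is cut and the C1' stereocentre becomes a carbonyl. C1' is insulated from the triad by C2', so it is best set last by reagent control, and the carbonyl provides an acyl carbon for fragment union. The forward reduction needs high face selectivity from the catalyst and must not trigger beta-elimination of O3'.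

**25 to 19 and 24.** The C1'–C4 (ring A) bond is cut. This is the most convergent cut: it separates the heteroaromatic half from the stereochemical half. The union must run without base and must tolerate the ester, the ketal, the beta-alkoxy carbonyl and the acidic methylene of 24.

**24 to 23, then to 20 and 21 (through 22).** The C4–Sn bond and then the C2 (ring A)–CH2 bond are cut. Both ring A carbons of 20 carry bromine of different reactivity, and the methylene carbon arrives with ring B in 21, so both rings are bought rather than built. The forward coupling must select C2–Br over C4–Br, and the stannylation must leave the acidic C–H bonds alone.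

**19 to 17 and 18.** The O5'–acyl bond is cut. In 17, O5' is the only free hydroxyl, so no selectivity question arises. The acylation must simply outrun re-closure of 17 to 16.

**17 to 16.** The C1'–S bond is cut and C1'–O5' is reconnected. The lactone ring keeps O5' hidden until the moment it is needed and supplies C1' at the acyl oxidation level. The opening needs a sulfur nucleophile that leaves the ketal intact.

**16 to 15, 14, 13 and 12.** These are functional-group changes: C1' oxidation level, the C1'–O and C2'–H bonds of a hydration, the ketal C–O bonds, and the benzoate. The ketal is placed before the oxidation so that the lactone can only be six-membered and cannot isomerise to a five-membered lactone through O4'. The hydration must therefore be mild enough to spare the ketal.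

**12 to 11.** The C3'–H bond is cut. The C3' stereocentre is set by hydride delivery to a ring ketone flanked by the two existing centres. The reduction must be 1,2 and not 1,4, and must come from the face opposite O4' and C6'.

**11 to 8 and 9 (through 10).** The C4'–C5' and O5'–C1' bonds are cut. One step then delivers two skeletal bonds, the ring and two adjacent stereocentres from a two-carbon aldehyde and a four-carbon diene, with every oxygen of C1'–C5' already in place. The forward step demands Z geometry at the diene terminus, endo topology and Re-face selectivity on 9. For that reason 8 carries a chiral alkoxy group matched to the chiral catalyst and a silyl group robust enough for isolation of 10 if needed.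

**8 to 7, 6, 3, and to 1 and 2 (through 4 and 5).** The O–Si bond, the O–benzoyl bond, the C4'–O bond (oxidation of the methyl group) and the O–C bond to the auxiliary are cut. This reduces the diene to a commercial enone and a recoverable chiral alcohol. Enolisation can occur only toward C4', and the second silylation must give the Z enol ether.

## Other disconnections considered

**Alternative 1:** Ring B is cut at O1–C2 and C4–C5, leaving the ring A acetaldehyde A2 and TosMIC A3. In the forward step the anion of A3 (K2CO3, MeOH) adds to the aldehyde of A2, the alkoxide closes onto the isocyanide carbon and loss of toluenesulfinate aromatises ring B to give A1 (van Leusen oxazole synthesis).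
- In its favour: ring B, with its acidic C2–H and the doubly activated methylene, does not exist during any metal-mediated step; no tin is used; and the annulation is a dependable, cheap reaction of aliphatic aldehydes.
- Against it here: A2 is a heteroarylacetaldehyde whose methylene is flanked by ring A and the formyl group, so enolisation and aldol self-condensation compete in basic methanol. Methanolic carbonate would also transesterify a hexadecanoate, which forces an ether on O5' (as in A1) and a silyl ether on O1'. This adds ether removal, acylation and desilylation after the key step, all on the most advanced intermediate.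
- Comparison: the cut says nothing about the four stereocentres, which A2 must already carry, so the stereochemical burden equals that of the chosen plan. Its mechanism is a polar addition–cyclisation–elimination cascade rather than a pericyclic ring construction. As a way of making ring B it is the equal of, and probably more reliable than, the Negishi step 13, and it is better in avoiding tin. It is worse in step economy, because the chosen plan reaches 24 in two steps from bought rings and joins it convergently with the ester already in place.

**Alternative 2:** The C3'–O bond and the two acetal C–O bonds are cut, giving the (E)-ene-diol A5 and benzaldehyde dimethyl acetal A6. In the forward step Re2O7 (heptavalent rhenium) converts the C5' hydroxyl of A5 into an allyl perrhenate, a [3,3] shift moves oxygen to C3' and the alkene to C4'=C5', and the reversible transposition is drained by acetalisation of O1'/O3' as the all-equatorial dioxane A4.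
- In its favour: C3' is derived from C1' under thermodynamic control without a chiral reagent, and the configuration at C5' of A5 is irrelevant. The (E)-propenyl group of A4 could then give C4'/C5' by syn dihydroxylation; the E alkene provides the required threo C4'/C5' pair, and attack anti to the allylic oxygen would provide the 3',4' relationship.
- Against it here: an oxophilic rhenium oxide must operate in the presence of two basic oxazole nitrogens and a heteroaryl carbinol that can ionise at C1', the only stereochemical source. Face selectivity in dihydroxylation of an acyclic allylic acetal is rarely high without a chiral ligand. Afterwards O4' and O5' are two free secondary hydroxyls with no intrinsic basis for acylating only O5'. The benzylidene acetal must finally be removed next to the ester.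
- Comparison: for the 1',3'-syn relationship this alternative is better than the chosen plan, which needs a stoichiometric chiral reductant in step 16. It is clearly weaker for the triad and for singling out O5', which the chosen plan obtains from the ring oxygen of 16. The step count would be similar at best, because A5 still needs an asymmetric step for C1'.

**Alternative 3:** Ring A is cut at O1–C2 (and, one step earlier, at the amide bond), leading to the alpha-acylamino aldehyde A8, itself assembled from L-serine A9 and oxazol-5-ylacetic acid A10. In the forward step PPh3, I2 and Et3N activate the amide of A8, the aldehyde enol oxygen closes onto the activated carbon and elimination aromatises ring A to give A7 (Robinson–Gabriel type cyclodehydration). The stereocentre of A9 would first direct the addition that creates C1' and is then erased on aromatisation.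
- In its favour: no cross-coupling and no tin; the inter-ring methylene is introduced by an amide coupling; C1' comes from a cheap chiral-pool centre; and the ester can already be present, so A7 needs only the same final deprotection as 26.
- Against it here: in A8 the silyloxy group at C1' is beta to the aldehyde, so amine-promoted beta-elimination competes with ring closure. The linear sequence is long (protection of A9, aldehyde formation, addition of a C2'–C6' nucleophile that must itself carry the triad, deprotection, acylation with A10, oxidation, cyclisation). The 1',3'-syn relationship would depend on the facial bias of that addition.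
- Comparison: at the fragment union (amide bond against palladium/copper acyl coupling) and in avoiding stoichiometric tin and copper, this alternative is equal or better. Mechanistically it builds ring A by polar cyclodehydration on the fully loaded chain, whereas the chosen plan attaches a ready-made ring A under neutral conditions. It is longer, and like alternative 1 it leaves the C3'–C5' problem to be solved elsewhere, which the chosen key step solves directly.

Key step: step 5

Assumption: 5-(chloromethyl)-1,3-oxazole 21 is taken to be a catalogue compound (otherwise one step from the commercial alcohol), and the diene oxygen substituents (menthyl for methyl, tert-butyldimethylsilyl for trimethylsilyl) are spectator changes that leave the bonds formed in the key step untouched.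

## Route

Step 1
Reactants: 1 (E)-4-methoxybut-3-en-2-one; 2 (1R,2S,5R)-menthol
Product: 3 (E)-4-[(1R,2S,5R)-menthyloxy]but-3-en-2-one
Conditions: PPTS (5 mol %), toluene, 85 °C, MeOH distilled off
Reagents that add atoms: none
Why: Acid-catalysed conjugate addition–elimination at C4 of the vinylogous ester exchanges methanol for the secondary alcohol (transetherification); removal of methanol drives the equilibrium, the E enone is the thermodynamic isomer and the menthyl stereocentres are untouched.

Step 2
Reactants: 3 (E)-4-[(1R,2S,5R)-menthyloxy]but-3-en-2-one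
Product: 6 (E)-1-hydroxy-4-[(1R,2S,5R)-menthyloxy]but-3-en-2-one, via silyl dienol ether 4 (not isolated), via alpha-silyloxy ketone 5 (not isolated)
Conditions: Me3SiOTf, Et3N, Et2O, 0 °C; filter, concentrate; mCPBA, hexane/CH2Cl2, −15 °C; aq. citric acid, THF, 0 °C
Reagents that add atoms: meta-chloroperoxybenzoic acid (mCPBA), O=C(OO)c1cccc(Cl)c1
Why: The methyl group is the only enolisable position, so soft enolisation gives the 2-silyloxy diene 4, whose silyl enol ether alkene is the most nucleophilic site for the peracid; epoxide opening with 1,4-silyl shift gives 5 and mild acid frees the primary alcohol (Rubottom oxidation).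

Step 3
Reactants: 6 (E)-1-hydroxy-4-[(1R,2S,5R)-menthyloxy]but-3-en-2-one
Product: 7 (E)-4-[(1R,2S,5R)-menthyloxy]-2-oxobut-3-en-1-yl benzoate
Conditions: BzCl, pyridine, DMAP (cat.), CH2Cl2, 0 °C
Reagents that add atoms: benzoyl chloride, O=C(Cl)c1ccccc1
Why: Nucleophile-catalysed acylation of a primary alcohol; the benzoate carries the future O4' through enol silylation and cycloaddition and makes the later intermediates UV-active.

Step 4
Reactants: 7 (E)-4-[(1R,2S,5R)-menthyloxy]-2-oxobut-3-en-1-yl benzoate
Product: 8 (1E,3Z)-4-benzoyloxy-1-[(1R,2S,5R)-menthyloxy]-3-(tert-butyldimethylsilyloxy)buta-1,3-diene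
Conditions: t-BuMe2SiOTf, Et3N, Et2O, 0 °C to 20 °C; filter through Celite, concentrate
Reagents that add atoms: tert-butyldimethylsilyl triflate, CC(C)(C)[Si](C)(C)OS(=O)(=O)C(F)(F)F
Why: Silyl triflate/amine enolisation can occur only toward the benzoyloxy-bearing carbon and should give the Z enol ether (silyloxy and benzoyloxy cis), the geometry favoured for alpha-acyloxy ketones; the bulkier silyl group makes the diene and its cycloadduct robust enough to handle.

Step 5
Reactants: 8 (1E,3Z)-4-benzoyloxy-1-[(1R,2S,5R)-menthyloxy]-3-(tert-butyldimethylsilyloxy)buta-1,3-diene; 9 acetaldehyde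
Product: 11 (2S,3R)-2-methyl-4-oxo-3,4-dihydro-2H-pyran-3-yl benzoate, via silyl enol ether cycloadduct 10 (not isolated)
Conditions: 9 (10 equiv), Eu(hfc)3 (tris[3-(heptafluoropropylhydroxymethylene)camphorato]europium, trivalent europium, 5 mol %, in the antipode that leads to (2S,3R)-11), CH2Cl2, −20 °C to 5 °C; then CF3CO2H, CH2Cl2, 0 °C; aq. NaHCO3
Reagents that add atoms: none
Why: The europium centre binds the aldehyde oxygen anti to the methyl group and the electron-rich diene 8 adds across the C=O bond in an asynchronous, concerted [4+2] cycloaddition in which C4'–C5' forms ahead of O5'–C1'; this is the lanthanide-catalysed cyclocondensation of 1-alkoxy-3-silyloxy dienes with aldehydes, precedented for the 4-acyloxy diene with acetaldehyde under achiral europium catalysis and for menthyloxy dienes under chiral europium catalysis. The six-membered ring is closed in the cycloaddition itself, both ring bonds being made suprafacially on the s-cis diene, so no separate cyclisation has to be arranged. The C4'/C5' relationship is fixed by topology: the 3Z geometry puts the benzoyloxy group on the outside of the diene, and the endo transition state (methyl endo, bulky catalyst exo) turns outside and endo substituents cis. The absolute configuration at C5' requires bonding to the Re face of acetaldehyde; it is controlled by the camphorato ligands of the catalyst, reinforced by the (1R,2S,5R)-menthyloxy group at C1', which in a matched pairing favours L-series adducts with aromatic aldehydes. The anomeric centre of 10 is also formed cis but is erased on unravelling. Trifluoroacetic acid ionises the allylic acetal of 10 with loss of menthol and the vinylogous silyl enol ether collapses to the enone, a path that does not enolise toward C4', so the cis relationship should survive a short, cold acid treatment. The selectivities needed are regiochemistry (secured by the matched polarity of diene termini and carbonyl), endo over exo, and Re over Si; material from the minor face would surface in step 16 as a separable diastereomer.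

Step 6
Reactants: 11 (2S,3R)-2-methyl-4-oxo-3,4-dihydro-2H-pyran-3-yl benzoate
Product: 12 (2S,3S,4S)-4-hydroxy-2-methyl-3,4-dihydro-2H-pyran-3-yl benzoate (4-O-benzoyl-L-fucal)
Conditions: NaBH4, CeCl3·7H2O, MeOH, −78 °C
Reagents that add atoms: none
Why: Luche reduction: CeCl3 enforces 1,2-addition to the enone and hydride attacks the half-chair from the face opposite the pseudo-axial benzoyloxy group and the methyl group, so the new C3' hydroxyl is cis to both (all-cis fucal array).

Step 7
Reactants: 12 (2S,3S,4S)-4-hydroxy-2-methyl-3,4-dihydro-2H-pyran-3-yl benzoate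
Product: 13 (2S,3S,4S)-2-methyl-3,4-dihydro-2H-pyran-3,4-diol (L-fucal)
Conditions: K2CO3 (0.2 equiv), MeOH, 20 °C
Reagents that add atoms: none
Why: Carbonate-catalysed methanolysis of the benzoate; the glycal enol ether is stable to base and no stereocentre is touched.

Step 8
Reactants: 13 (2S,3S,4S)-2-methyl-3,4-dihydro-2H-pyran-3,4-diol
Product: 14 3,4-O-isopropylidene-L-fucal (6-deoxy-3,4-O-isopropylidene-L-galactal)
Conditions: Me2C(OMe)2, PPTS (cat.), acetone, 20 °C
Reagents that add atoms: 2,2-dimethoxypropane, COC(C)(C)OC
Why: Acid-catalysed transketalisation engages the cis-3',4'-diol as a cis-fused dioxolane, PPTS being too weak to add methanol to the enol ether; tying O3'/O4' at this point guarantees that the later lactone can only be six-membered.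

Step 9
Reactants: 14 3,4-O-isopropylidene-L-fucal
Product: 15 2,6-dideoxy-3,4-O-isopropylidene-L-lyxo-hexopyranose (anomeric mixture)
Conditions: Ph3P·HBr (5 mol %), THF/H2O (20:1), 20 °C
Reagents that add atoms: water, O
Why: Mild acid-catalysed hydration of the glycal enol ether: protonation at C2' and capture of the oxocarbenium ion by water at C1', under conditions that leave ketals intact; the anomeric mixture is of no consequence.

Step 10
Reactants: 15 2,6-dideoxy-3,4-O-isopropylidene-L-lyxo-hexopyranose
Product: 16 2,6-dideoxy-3,4-O-isopropylidene-L-lyxo-hexono-1,5-lactone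
Conditions: TEMPO (0.2 equiv), PhI(OAc)2, CH2Cl2, 20 °C
Reagents that add atoms: none
Why: Oxoammonium-mediated oxidation of the lactol to the delta-lactone under near-neutral conditions; no other oxidisable group is present.

Step 11
Reactants: 16 2,6-dideoxy-3,4-O-isopropylidene-L-lyxo-hexono-1,5-lactone
Product: 17 S-ethyl 2-[(4S,5R)-5-[(1S)-1-hydroxyethyl]-2,2-dimethyl-1,3-dioxolan-4-yl]ethanethioate
Conditions: AlMe3, EtSH, CH2Cl2, 0 °C; then 16, 0 °C to 20 °C; aq. potassium sodium tartrate, 0 °C; used at once
Reagents that add atoms: ethanethiol, CCS
Why: The aluminium thiolate formed in the flask transfers ethanethiolate to the lactone carbonyl while aluminium holds the departing alkoxide (thiolytic lactone opening), unmasking O5' as the only free hydroxyl; low temperature, a buffered quench and immediate acylation limit re-closure.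

Step 12
Reactants: 17 S-ethyl 2-[(4S,5R)-5-[(1S)-1-hydroxyethyl]-2,2-dimethyl-1,3-dioxolan-4-yl]ethanethioate; 18 hexadecanoyl (palmitoyl) chloride
Product: 19 (1S)-1-[(4R,5S)-5-[2-(ethylsulfanyl)-2-oxoethyl]-2,2-dimethyl-1,3-dioxolan-4-yl]ethyl hexadecanoate
Conditions: pyridine, DMAP (cat.), CH2Cl2, 0 °C
Reagents that add atoms: none
Why: DMAP-catalysed O-acylation of the single free secondary hydroxyl by the acid chloride; thioester and ketal are inert and the mild base does not cause beta-elimination of O3'.

Step 13
Reactants: 20 2,4-dibromo-1,3-oxazole; 21 5-(chloromethyl)-1,3-oxazole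
Product: 23 4-bromo-2-(1,3-oxazol-5-ylmethyl)-1,3-oxazole, via heterobenzylic zinc chloride 22 (not isolated)
Conditions: 21, Zn dust, LiCl, THF, 25 °C; then 20, Pd(PPh3)4 (zerovalent palladium, 3 mol %), THF, 25 °C to 40 °C
Reagents that add atoms: none
Why: LiCl-assisted zinc insertion into the heterobenzylic C–Cl bond gives 22, which undergoes Negishi coupling at the C2–Br bond of 20, the bond flanked by O and N that adds to zerovalent palladium first; the weakly basic zinc reagent leaves the new acidic methylene and the ring B C2–H alone.

Step 14
Reactants: 23 4-bromo-2-(1,3-oxazol-5-ylmethyl)-1,3-oxazole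
Product: 24 2-(1,3-oxazol-5-ylmethyl)-4-(tributylstannyl)-1,3-oxazole
Conditions: (Bu3Sn)2, Pd(PPh3)4 (zerovalent palladium, 5 mol %), toluene, 100 °C
Reagents that add atoms: hexabutylditin, CCCC[Sn](CCCC)(CCCC)[Sn](CCCC)(CCCC)CCCC
Why: Palladium-catalysed stannylation of the heteroaryl bromide (oxidative addition, Sn–Sn transmetallation, reductive elimination) under neutral conditions, which avoids halogen–lithium exchange next to acidic C–H bonds.

Step 15
Reactants: 19 (1S)-1-[(4R,5S)-5-[2-(ethylsulfanyl)-2-oxoethyl]-2,2-dimethyl-1,3-dioxolan-4-yl]ethyl hexadecanoate; 24 2-(1,3-oxazol-5-ylmethyl)-4-(tributylstannyl)-1,3-oxazole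
Product: 25 (1S)-1-[(4R,5S)-2,2-dimethyl-5-[2-oxo-2-[2-(1,3-oxazol-5-ylmethyl)-1,3-oxazol-4-yl]ethyl]-1,3-dioxolan-4-yl]ethyl hexadecanoate
Conditions: Pd2(dba)3 (zerovalent palladium, 2.5 mol %), P(2-furyl)3 (10 mol %), CuO2PPh2 (monovalent copper diphenylphosphinate, 1.5 equiv), THF, 50 °C
Reagents that add atoms: none
Why: Liebeskind–Srogl ketone synthesis: zerovalent palladium inserts into the C(O)–S bond, the copper phosphinate takes up thiolate and tin so that transmetallation needs no base, and reductive elimination forms the C1'–C4 (ring A) bond; the ester, the ketal, the beta-alkoxy ketone product and the acidic methylene never meet a base.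

Step 16
Reactants: 25 (1S)-1-[(4R,5S)-2,2-dimethyl-5-[2-oxo-2-[2-(1,3-oxazol-5-ylmethyl)-1,3-oxazol-4-yl]ethyl]-1,3-dioxolan-4-yl]ethyl hexadecanoate
Product: 26 (1S)-1-[(4R,5S)-5-[(2R)-2-hydroxy-2-[2-(1,3-oxazol-5-ylmethyl)-1,3-oxazol-4-yl]ethyl]-2,2-dimethyl-1,3-dioxolan-4-yl]ethyl hexadecanoate
Conditions: (S)-2-methyl-CBS-oxazaborolidine (0.5 equiv), BH3·SMe2, THF, −30 °C; MeOH quench
Reagents that add atoms: none
Why: Corey–Bakshi–Shibata reduction: the ketone binds the oxazaborolidine boron with the planar oxazolyl group as the large substituent and the (S)-catalyst delivers hydride to give the (R)-carbinol, as with aryl alkyl ketones; because the new centre is set by the reagent, any antipodal material carried from step 5 becomes a diastereomer that chromatography removes.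

Step 17
Reactants: 26 (1S)-1-[(4R,5S)-5-[(2R)-2-hydroxy-2-[2-(1,3-oxazol-5-ylmethyl)-1,3-oxazol-4-yl]ethyl]-2,2-dimethyl-1,3-dioxolan-4-yl]ethyl hexadecanoate
Product: 27 (2S,3S,4S,6R)-3,4,6-trihydroxy-6-[2-(1,3-oxazol-5-ylmethyl)-1,3-oxazol-4-yl]hexan-2-yl hexadecanoate (target)
Conditions: AcOH/H2O (4:1), 40 °C
Reagents that add atoms: none
Why: Mild aqueous acid hydrolyses the cis-fused dioxolane; acid is chosen because acyl migration from O5' to O4' is slow under acidic conditions, and no base is used after the ester is in place.

## Compound list

1 | (E)-4-methoxybut-3-en-2-one | CO/C=C/C(C)=O | starting material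
2 | (1R,2S,5R)-menthol | C[C@@H]1CC[C@H]([C@@H](C1)O)C(C)C | starting material
3 | (E)-4-[(1R,2S,5R)-menthyloxy]but-3-en-2-one | C[C@@H]1CC[C@H]([C@@H](C1)O/C=C/C(C)=O)C(C)C | intermediate
4 | (E)-1-[(1R,2S,5R)-menthyloxy]-3-(trimethylsilyloxy)buta-1,3-diene (not isolated) | C[C@@H]1CC[C@H]([C@@H](C1)O/C=C/C(=C)O[Si](C)(C)C)C(C)C | intermediate
5 | (E)-4-[(1R,2S,5R)-menthyloxy]-1-(trimethylsilyloxy)but-3-en-2-one (not isolated) | C[C@@H]1CC[C@H]([C@@H](C1)O/C=C/C(=O)CO[Si](C)(C)C)C(C)C | intermediate
6 | (E)-1-hydroxy-4-[(1R,2S,5R)-menthyloxy]but-3-en-2-one | C[C@@H]1CC[C@H]([C@@H](C1)O/C=C/C(=O)CO)C(C)C | intermediate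
7 | (E)-4-[(1R,2S,5R)-menthyloxy]-2-oxobut-3-en-1-yl benzoate | C[C@@H]1CC[C@H]([C@@H](C1)O/C=C/C(=O)COC(=O)c2ccccc2)C(C)C | intermediate
8 | (1E,3Z)-4-benzoyloxy-1-[(1R,2S,5R)-menthyloxy]-3-(tert-butyldimethylsilyloxy)buta-1,3-diene | C[C@@H]1CC[C@H]([C@@H](C1)O/C=C/C(O[Si](C)(C)C(C)(C)C)=C/OC(=O)c2ccccc2)C(C)C | intermediate
9 | acetaldehyde | CC=O | starting material
10 | (2S,3R,6S)-4-(tert-butyldimethylsilyloxy)-6-[(1R,2S,5R)-menthyloxy]-2-methyl-3,6-dihydro-2H-pyran-3-yl benzoate, all-cis (not isolated) | C[C@@H]1CC[C@H]([C@@H](C1)O[C@@H]2C=C(O[Si](C)(C)C(C)(C)C)[C@H](OC(=O)c3ccccc3)[C@H](C)O2)C(C)C | intermediate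
11 | (2S,3R)-2-methyl-4-oxo-3,4-dihydro-2H-pyran-3-yl benzoate (cis) | C[C@@H]1OC=CC(=O)[C@@H]1OC(=O)c2ccccc2 | intermediate
12 | (2S,3S,4S)-4-hydroxy-2-methyl-3,4-dihydro-2H-pyran-3-yl benzoate (4-O-benzoyl-L-fucal) | C[C@@H]1OC=C[C@H](O)[C@@H]1OC(=O)c2ccccc2 | intermediate
13 | (2S,3S,4S)-2-methyl-3,4-dihydro-2H-pyran-3,4-diol (L-fucal) | C[C@@H]1OC=C[C@H](O)[C@@H]1O | intermediate
14 | 3,4-O-isopropylidene-L-fucal | C[C@@H]1OC=C[C@@H]2OC(C)(C)O[C@H]12 | intermediate
15 | 2,6-dideoxy-3,4-O-isopropylidene-L-lyxo-hexopyranose (anomeric mixture) | C[C@@H]1OC(O)C[C@@H]2OC(C)(C)O[C@H]12 | intermediate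
16 | 2,6-dideoxy-3,4-O-isopropylidene-L-lyxo-hexono-1,5-lactone | C[C@@H]1OC(=O)C[C@@H]2OC(C)(C)O[C@H]12 | intermediate
17 | S-ethyl 2-[(4S,5R)-5-[(1S)-1-hydroxyethyl]-2,2-dimethyl-1,3-dioxolan-4-yl]ethanethioate | O[C@@H](C)[C@H]1OC(C)(C)O[C@H]1CC(=O)SCC | intermediate
18 | hexadecanoyl (palmitoyl) chloride | CCCCCCCCCCCCCCCC(Cl)=O | starting material
19 | (1S)-1-[(4R,5S)-5-[2-(ethylsulfanyl)-2-oxoethyl]-2,2-dimethyl-1,3-dioxolan-4-yl]ethyl hexadecanoate | CCCCCCCCCCCCCCCC(=O)O[C@@H](C)[C@H]1OC(C)(C)O[C@H]1CC(=O)SCC | intermediate
20 | 2,4-dibromo-1,3-oxazole | Brc1coc(Br)n1 | starting material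
21 | 5-(chloromethyl)-1,3-oxazole | ClCc1cnco1 | starting material
22 | (1,3-oxazol-5-ylmethyl)zinc chloride (not isolated) | Cl[Zn]Cc1cnco1 | intermediate
23 | 4-bromo-2-(1,3-oxazol-5-ylmethyl)-1,3-oxazole | Brc1coc(Cc2cnco2)n1 | intermediate
24 | 2-(1,3-oxazol-5-ylmethyl)-4-(tributylstannyl)-1,3-oxazole | CCCC[Sn](CCCC)(CCCC)c1coc(Cc2cnco2)n1 | intermediate
25 | (1S)-1-[(4R,5S)-2,2-dimethyl-5-[2-oxo-2-[2-(1,3-oxazol-5-ylmethyl)-1,3-oxazol-4-yl]ethyl]-1,3-dioxolan-4-yl]ethyl hexadecanoate | CCCCCCCCCCCCCCCC(=O)O[C@@H](C)[C@H]1OC(C)(C)O[C@H]1CC(=O)c1coc(Cc2cnco2)n1 | intermediate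
26 | (1S)-1-[(4R,5S)-5-[(2R)-2-hydroxy-2-[2-(1,3-oxazol-5-ylmethyl)-1,3-oxazol-4-yl]ethyl]-2,2-dimethyl-1,3-dioxolan-4-yl]ethyl hexadecanoate | CCCCCCCCCCCCCCCC(=O)O[C@@H](C)[C@H]1OC(C)(C)O[C@H]1C[C@@H](O)c1coc(Cc2cnco2)n1 | intermediate
27 | (2S,3S,4S,6R)-3,4,6-trihydroxy-6-[2-(1,3-oxazol-5-ylmethyl)-1,3-oxazol-4-yl]hexan-2-yl hexadecanoate | CCCCCCCCCCCCCCCC(=O)O[C@@H](C)[C@@H](O)[C@@H](O)C[C@@H](O)c1coc(Cc2cnco2)n1 | target

## Step count and least certain steps

Total: 17 steps. Longest linear sequence: 15 steps (steps 1–12 and 15–17, from 1 to 27). The ring fragment 24 takes 2 steps (13 and 14).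

**Step 5 (key step).** Acetaldehyde offers little steric difference between its faces, so facial discrimination may be incomplete even with the matched auxiliary and catalyst. The less nucleophilic acyloxy diene may also react slowly, leaving room for aldehyde self-condensation or for a stepwise aldol-type pathway that erodes the cis relationship. Fallback: starting from 8 and 9, the cycloaddition is run with the achiral shift reagent Eu(fod)3 (tris(6,6,7,7,8,8,8-heptafluoro-2,2-dimethyl-3,5-octanedionato)europium, trivalent europium), and the silyl enol ether acetal 10 is isolated on base-washed silica instead of being unravelled. Because the auxiliary is still attached, the wrong-face product is not an enantiomer but the D-series menthyl glycoside F1, which is removed by chromatography or crystallisation. Pure 10 is then treated with trifluoroacetic acid as in step 5, and the route is rejoined at 11.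

**Step 11.** The delta-hydroxy thioester may re-close to the lactone with loss of thiol during work-up or before acylation is complete, and the Lewis-acidic aluminium reagent may attack the ketal. Fallback: starting from 16, the lactone is saponified with one equivalent of KOH to the potassium 2,6-dideoxy-3,4-O-isopropylidene-L-lyxo-hexonate F2, which is alkylated in DMF with benzyl bromide to the benzyl delta-hydroxy ester F3. This is acylated with 18 (pyridine, DMAP) to the benzyl ester hexadecanoate F4 and hydrogenolysed (H2, Pd/C) to the carboxylic acid F5. Steglich thioesterification (EtSH, dicyclohexylcarbodiimide, DMAP) then returns to the route at 19, and a free hydroxy thioester never exists.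

**Step 13.** Site selectivity may be incomplete (oxidative addition at C4–Br or double coupling), and the heterobenzylic zinc reagent may homo-couple or react through its ring carbon. Fallback: the polarity is reversed. Starting from 20, bromine–magnesium exchange at C2 with i-PrMgCl·LiCl at −20 °C gives (4-bromo-1,3-oxazol-2-yl)magnesium chloride F6, and transmetallation with ZnCl2 gives (4-bromo-1,3-oxazol-2-yl)zinc chloride F7. This is coupled with the benzylic-type chloride 21 under Pd(PPh3)4 catalysis (zerovalent palladium), returning to the route at 23.

**Step 15.** Oxidative addition into an S-alkyl thioester may be slow, the stannane may protodestannylate, and the oxazole nitrogens may sequester copper or palladium. Fallback: starting from 19, Fukuyama reduction (Et3SiH, Pd/C) gives the aldehyde F8. Starting from 23, a copper-catalysed aromatic Finkelstein exchange (NaI, CuI, trans-N,N'-dimethylcyclohexane-1,2-diamine, dioxane) gives 4-iodo-2-(1,3-oxazol-5-ylmethyl)-1,3-oxazole F9. Nozaki–Hiyama–Kishi coupling of F8 and F9 (CrCl2, divalent chromium, with catalytic NiCl2, DMF) gives the C1' carbinol as an epimer mixture F10; the non-basic organochromium species tolerates the acidic methylene and the ester. Dess–Martin oxidation returns to the route at 25.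

**Step 16.** Face selectivity may be insufficient if the oxazole nitrogen or the beta-oxygen competes for boron and disturbs the usual large/small differentiation. Fallback: starting from 25, the reduction is accepted with whatever selectivity it shows and the (1'S)-epimer F11 is separated from 26. F11 is inverted by Mitsunobu reaction with chloroacetic acid (PPh3, diisopropyl azodicarboxylate) to the (1'R)-chloroacetate F12. The chloroacetyl group is then removed selectively with thiourea and NaHCO3 in ethanol, which leaves the hexadecanoate untouched, and the route is rejoined at 26.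

Further compounds

F1 | step 5 | (2R,3S,6R)-4-(tert-butyldimethylsilyloxy)-6-[(1R,2S,5R)-menthyloxy]-2-methyl-3,6-dihydro-2H-pyran-3-yl benzoate (D-series diastereomer of 10) | C[C@@H]1CC[C@H]([C@@H](C1)O[C@H]2C=C(O[Si](C)(C)C(C)(C)C)[C@@H](OC(=O)c3ccccc3)[C@@H](C)O2)C(C)C
F2 | step 11 | potassium 2,6-dideoxy-3,4-O-isopropylidene-L-lyxo-hexonate | O[C@@H](C)[C@H]1OC(C)(C)O[C@H]1CC(=O)[O-].[K+]
F3 | step 11 | benzyl 2-[(4S,5R)-5-[(1S)-1-hydroxyethyl]-2,2-dimethyl-1,3-dioxolan-4-yl]acetate | O[C@@H](C)[C@H]1OC(C)(C)O[C@H]1CC(=O)OCc1ccccc1
F4 | step 11 | (1S)-1-[(4R,5S)-5-(2-benzyloxy-2-oxoethyl)-2,2-dimethyl-1,3-dioxolan-4-yl]ethyl hexadecanoate | CCCCCCCCCCCCCCCC(=O)O[C@@H](C)[C@H]1OC(C)(C)O[C@H]1CC(=O)OCc1ccccc1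
F5 | step 11 | 2-[(4S,5R)-5-[(1S)-1-(hexadecanoyloxy)ethyl]-2,2-dimethyl-1,3-dioxolan-4-yl]acetic acid | CCCCCCCCCCCCCCCC(=O)O[C@@H](C)[C@H]1OC(C)(C)O[C@H]1CC(=O)O
F6 | step 13 | (4-bromo-1,3-oxazol-2-yl)magnesium chloride | Cl[Mg]c1nc(Br)co1
F7 | step 13 | (4-bromo-1,3-oxazol-2-yl)zinc chloride | Cl[Zn]c1nc(Br)co1
F8 | step 15 | (1S)-1-[(4R,5S)-2,2-dimethyl-5-(2-oxoethyl)-1,3-dioxolan-4-yl]ethyl hexadecanoate | CCCCCCCCCCCCCCCC(=O)O[C@@H](C)[C@H]1OC(C)(C)O[C@H]1CC=O
F9 | step 15 | 4-iodo-2-(1,3-oxazol-5-ylmethyl)-1,3-oxazole | Ic1coc(Cc2cnco2)n1
F10 | step 15 | (1S)-1-[(4R,5S)-5-[2-hydroxy-2-[2-(1,3-oxazol-5-ylmethyl)-1,3-oxazol-4-yl]ethyl]-2,2-dimethyl-1,3-dioxolan-4-yl]ethyl hexadecanoate (C1' epimer mixture) | CCCCCCCCCCCCCCCC(=O)O[C@@H](C)[C@H]1OC(C)(C)O[C@H]1CC(O)c1coc(Cc2cnco2)n1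
F11 | step 16 | (1S)-1-[(4R,5S)-5-[(2S)-2-hydroxy-2-[2-(1,3-oxazol-5-ylmethyl)-1,3-oxazol-4-yl]ethyl]-2,2-dimethyl-1,3-dioxolan-4-yl]ethyl hexadecanoate | CCCCCCCCCCCCCCCC(=O)O[C@@H](C)[C@H]1OC(C)(C)O[C@H]1C[C@H](O)c1coc(Cc2cnco2)n1
F12 | step 16 | (1S)-1-[(4R,5S)-5-[(2R)-2-(chloroacetoxy)-2-[2-(1,3-oxazol-5-ylmethyl)-1,3-oxazol-4-yl]ethyl]-2,2-dimethyl-1,3-dioxolan-4-yl]ethyl hexadecanoate | CCCCCCCCCCCCCCCC(=O)O[C@@H](C)[C@H]1OC(C)(C)O[C@H]1C[C@@H](OC(=O)CCl)c1coc(Cc2cnco2)n1
A1 | alternative 1 | bis-oxazole with O5' 4-methoxybenzyl ether, O1' tert-butyldimethylsilyl ether and O3'/O4' acetonide | COc1ccc(CO[C@@H](C)[C@H]2OC(C)(C)O[C@H]2C[C@@H](O[Si](C)(C)C(C)(C)C)c2coc(Cc3cnco3)n2)cc1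
A2 | alternative 1 | ring A acetaldehyde with the same protected chain | COc1ccc(CO[C@@H](C)[C@H]2OC(C)(C)O[C@H]2C[C@@H](O[Si](C)(C)C(C)(C)C)c2coc(CC=O)n2)cc1
A3 | alternative 1 | TosMIC (4-toluenesulfonylmethyl isocyanide) | Cc1ccc(cc1)S(=O)(=O)C[N+]#[C-]
A4 | alternative 2 | all-cis 2-phenyl-4-[2-(1,3-oxazol-5-ylmethyl)-1,3-oxazol-4-yl]-6-[(E)-prop-1-enyl]-1,3-dioxane | C/C=C/[C@@H]1C[C@H](c2coc(Cc3cnco3)n2)O[C@H](c2ccccc2)O1
A5 | alternative 2 | (1R,3E)-1-[2-(1,3-oxazol-5-ylmethyl)-1,3-oxazol-4-yl]hex-3-ene-1,5-diol (either C5 epimer) | CC(O)/C=C/C[C@@H](O)c1coc(Cc2cnco2)n1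
A6 | alternative 2 | benzaldehyde dimethyl acetal | COC(OC)c1ccccc1
A7 | alternative 3 | target protected as C1' tert-butyldimethylsilyl ether and C3'/C4' acetonide | CCCCCCCCCCCCCCCC(=O)O[C@@H](C)[C@H]1OC(C)(C)O[C@H]1C[C@@H](O[Si](C)(C)C(C)(C)C)c1coc(Cc2cnco2)n1
A8 | alternative 3 | alpha-(1,3-oxazol-5-ylacetamido) aldehyde with the same protected chain (alpha centre unspecified) | CCCCCCCCCCCCCCCC(=O)O[C@@H](C)[C@H]1OC(C)(C)O[C@H]1C[C@@H](O[Si](C)(C)C(C)(C)C)C(C=O)NC(=O)Cc1cnco1
A9 | alternative 3 | L-serine | N[C@@H](CO)C(=O)O
A10 | alternative 3 | 2-(1,3-oxazol-5-yl)acetic acid | OC(=O)Cc1cnco1
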